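## Analysis of the target

The target (C31H44O4) is a tetracycle built around a six-membered ring A, C1(=O)–C2–C3(OH)–C4(OH)–C5(O)=C6, in which C2 carries a geranyl group and C6 a prenyl group. Ring B is the cyclohexene C2–C7–C8=C9(CH3)–C10–C3, ring C the cyclopentane C3–C10–C11–C12–C4 and ring D the dihydrofuran C4–C12–C13(CH3)2–O–C5, whose oxygen is the enol-ether oxygen of the vinylogous ester C1(=O)–C6=C5–O. The five stereocentres are contiguous (C2 R, C3 R, C4 R, C10 S, C12 S in these labels): C2 is an all-carbon quaternary centre, C3 and C4 are neighbouring tertiary carbinols, and rings A, B and D all leave ring C on the same face, so the two hydroxyl groups and the hydrogens on C10 and C12 are mutually cis. Only three relations are independent: geranyl on C2 trans to C11 across ring B, the cis-diol, and C13 on the side of C5. The molecule is sensitive through its β-hydroxy ketone (C3–OH/C1=O, retro-aldol), its vinylogous ester and four trisubstituted olefins, which exclude strong protic acid, strong base late in the route and any unselective electrophilic oxidant. The difficulty lies in the quaternary centre C2 wedged between a ketone and a tertiary carbinol, in oxidising C3 in the presence of the olefins, and in closing rings C and D onto one carbonyl carbon with control of C12. The strategy rests on reading ring A as a dearomatised 1,2,4-trioxygenated benzene: C1, C4 and C5 bear oxygen, C2 is the ortho carbon of the C1 oxygen, and its second substituent C7–C8=C9 is an allyl unit, so the bond C2–C7 can be made by allylating a phenol at an already substituted ortho carbon.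

## Retrosynthetic reasoning

**30 to 29 (C4–C12 and C13–O).** Rings C and D are opened together. Both bonds belong to the prenyl unit on C10, which in ketol 29 already hangs next to the C4 ketone, and both closures are five-membered. Forward, a Lewis acid must make C12 attack C4 and let the C5 enol oxygen take up the C13 cation. The tether fixes the configuration at C4 (cis-diol), and only one orientation of the olefin can close ring D, which fixes C12.

**29 to 28 (C3–O).** The C3 hydroxyl is removed next, because C3 is α to the C4 ketone only as long as ring C is open; after the Prins closure it could no longer be oxidised. Forward, an enolate must be generated at C3 only and oxidised by an electrophilic oxygen-transfer reagent that ignores olefins, from the face opposite the C7–C8=C9 arc of ring B.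

**28 to 26 (two O–CH3 bonds).** The C4 ketone and the C5 enol of 28 are traced back to the two enol methyl ethers of dienone 26 (passing through 27). This links ring A to an aromatic precursor with methoxy groups on C4 and C5. Forward, the C4 enol ether hydrolyses by C-protonation and the C5 methoxy group, then part of a 2-methoxy-ene-1,4-dione, is displaced by hydroxide.

**26 to 25 (C2–C7, the key disconnection).** Cutting C2–C7 rearomatises ring A and turns ring B into an allylic side chain on C3. No other bond of 26 gives back a benzene ring, and this one removes a ring and the quaternary centre at once. Forward, phenol 25 must be alkylated at its geranyl-bearing ortho carbon by the (Z)-allylic carbonate under a chiral zerovalent palladium catalyst, with the face of C2 chosen relative to the existing C10 centre.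

**25 to 17 (side-chain olefin: C9–CH3, C8–C7, C9–C8).** The (Z)-trisubstituted allylic carbonate is taken back through alcohol 22 and enoate 21 to ynoate 20, and from there through dibromo-olefin 18 to aldehyde 17. The C9 methyl is disconnected because syn-addition of an organocopper methyl donor to an ynoate gives exactly the geometry needed for the six-membered closure (C10 cis to C7). Olefination of a methyl ketone would not.

**17 to 10 (aryl–geranyl and aryl–prenyl bonds).** The two allyl groups on the ring are removed, geranyl (from 13) at the future C2 and prenyl (from 7) at the future C6, leading back through 15 and 12 to silyl ether 10. Both positions are ortho to the methoxymethyl-protected oxygen, so each bond can be made by directed metalation and copper-mediated allylation, first at the carbon flanked by two oxygens, then at the remaining ortho carbon.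

**10 to 6 and 7 (C10–C11).** The benzylic stereocentre is disconnected at its bond to the prenyl methylene. Forward, the enolate of arylacetyl imide 6 is alkylated with 7 under control of the oxazolidinone, and the imide is then reduced (8, 9). The (R)-auxiliary is required for the S configuration of C10 in 25, and a valine-derived auxiliary is used because it has no aromatic C–H to interfere two steps earlier.

**6 to 1 and 2 (C1–O and N-acyl bond).** The oxygen on the future C1 is removed back to imide 3, which comes from acid 1 and auxiliary 2. The C3 carbon substituent is carried in from the start, because once prenyl and geranyl groups are on the ring the last aromatic position can no longer be halogenated or metalated selectively. Forward, the only ring C–H of 3 with no ortho neighbour is borylated under steric control and oxidised to phenol 5.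

## Alternatives that were turned down

**Alternative 1:** Rings A and D are left open and ring C is disconnected at C3–C4. Forward, SmI2 (divalent samarium) reduces the ketone of the α-keto ester in the ring B ketone A1, and the ketyl adds to the C3 carbonyl to give the bicyclic cis-diol ester A2.
- For: reductive ketyl–carbonyl coupling is a dependable route to two adjacent tertiary carbinols, and bridging of both oxygens by trivalent samarium gives the cis-diol directly. On the C3/C4 diol this plan is stronger than the chosen one, which needs an enolate hydroxylation and a tether-controlled closure for the same relation.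
- Against: A1 must already hold C2, C10 and C12 in the right configuration on a non-aromatic skeleton, which means three separate asymmetric operations before the key step, one of them a quaternary centre beside two carbonyls. SmI2 has to discriminate three ketones (C1, C3, C4). After A2, ring A must still be closed by acylating C6 with the C5 ester and ring D by enol-ether formation from the C13 silyl ether, both on a base-sensitive β-hydroxy ketone.
- In exchange, the chosen strategy brings ring A in complete from a flat arene and needs three steps after its key step.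

**Alternative 2:** Rings B, C and D are disconnected at once (C3–C10, C4–C12, C13–O), back to the monocyclic triketone A3 whose C2 side chain carries the C9 ketone and the terminal prenyl unit. Forward, pyrrolidinium acetate triggers the aldol of C10 onto C3, and BF3·OEt2 then drives the Prins addition of C12 to C4 and capture of C13 by the C5 enol oxygen, giving the tetracyclic ketone A4.
- For: three rings and four stereocentres from one stereocentre in one flask. On step count this plan is clearly stronger if the cascade runs as drawn.
- Against: the enamine of the C9 ketone must react through C10 and not C8, and with C3 and not the equally reachable C1. A3 is a vicinal polycarbonyl array that hydrates and enolises, with C2 between two acyl groups (retro-Claisen). C10 is created without an evident control element. A4 lacks the C9 methyl and the C8=C9 olefin, which would have to be added by regioselective enol triflate formation towards C8 and cross-coupling beside two free tertiary alcohols. A3 also needs its own enantioselective quaternary-centre synthesis.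
- In exchange, the chosen route spreads the same bond formations over separately controllable steps (C2 by catalyst, C3 by convex-face oxidation, C4 and C12 by the tether) and carries the C8=C9–CH3 unit from the start.

**Alternative 3:** Ring B is disconnected at C3–C10 in an achiral precursor, the 2,2-disubstituted cyclohexane-1,3,5-trione A5. Forward, a proline-type catalyst forms the enamine of the side-chain C9 ketone, and C10 adds to one of the two mirror-related ring carbonyls to give the bicyclic ketol A6.
- For: C2, the C3 carbinol and C10 arise in one catalytic step from a symmetrical compound by a well-understood enamine aldol, without an auxiliary. In economy of the asymmetric step it is stronger than the chosen route, which uses an auxiliary for C10 and a chiral catalyst for C2, and it installs the C3 oxygen without a separate oxidation.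
- Against: A5 is a vinylogous acid (its C4 and C6 methylenes lie between carbonyls), so the carbonyls to be differentiated are largely enolised and poorly electrophilic, and the acid competes for the amine. A6 is far from the target: C4 must still be oxidised, C6 prenylated, the C5 enol ether and rings C and D formed, and the C9 ketone turned into the methyl-bearing olefin, each with a regiochemical choice (C4 or C6, C8 or C10).
- In exchange, the chosen strategy starts from a ring A that already has oxygen on C1, C4 and C5 and carbon on C2, C3 and C6, so after the key step only C3 has to be functionalised.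

Key step: step 17

Assumption: the sense of induction of the Trost ligand on this substrate cannot be assigned from a model with confidence, so the choice of enantiomer is fixed by the facial preference that the first run shows. Compounds 1, 2, 7 and 13 are taken as commercial.

Abbreviation in names: Ar = 2-[(2E)-3,7-dimethylocta-2,6-dien-1-yl]-5,6-dimethoxy-3-(methoxymethoxy)-4-(3-methylbut-2-en-1-yl)phenyl, the fully substituted ring of 15 to 23.

## Route

Step 1
Reactants: 1 (2,3-dimethoxyphenyl)acetic acid; 2 (4R)-4-isopropyl-1,3-oxazolidin-2-one
Product: 3 (4R)-3-[(2,3-dimethoxyphenyl)acetyl]-4-isopropyl-1,3-oxazolidin-2-one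
Conditions: t-BuCOCl, Et3N, THF, −20 °C; then LiCl, 2, −20 °C → rt
Reagents that add atoms: none
Why: N-acylation of the oxazolidinone through the pivaloyl mixed anhydride (attachment of an Evans auxiliary); the anhydride is attacked at the less hindered arylacetyl carbonyl and LiCl activates the oxazolidinone under mild base.

Step 2
Reactants: 3 arylacetyl imide
Product: 5 (4R)-3-[(5-hydroxy-2,3-dimethoxyphenyl)acetyl]-4-isopropyl-1,3-oxazolidin-2-one, via aryl pinacol boronate 4 (not isolated)
Conditions: [Ir(OMe)(cod)]2 (1.5 mol %), 4,4′-di-tert-butyl-2,2′-bipyridine (3 mol %), B2pin2, THF, 80 °C; then KHSO5 (as 2KHSO5·KHSO4·K2SO4), acetone/H2O, rt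
Reagents that add atoms: potassium peroxymonosulfate, [K+].[O-]S(=O)(=O)OO
Why: Sterically governed iridium-catalysed aromatic C–H borylation takes place at the only ring C–H without an ortho substituent (the future C1), and the boronate is oxidised in the same flask to the phenol (one-pot borylation/oxidation). The valine-derived auxiliary offers no competing aromatic C–H.

Step 3
Reactants: 5 phenol imide
Product: 6 (4R)-3-{[2,3-dimethoxy-5-(methoxymethoxy)phenyl]acetyl}-4-isopropyl-1,3-oxazolidin-2-one
Conditions: MeOCH2Cl, i-Pr2NEt, CH2Cl2, 0 °C → rt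
Reagents that add atoms: chloromethyl methyl ether, COCCl
Why: O-Alkylation of the phenol to its methoxymethyl ether, which later directs two ortho-metalations; the amine base is too weak to enolise the imide.

Step 4
Reactants: 6 methoxymethyl-protected imide; 7 prenyl bromide (1-bromo-3-methylbut-2-ene)
Product: 8 (4R)-3-{(2R)-2-[2,3-dimethoxy-5-(methoxymethoxy)phenyl]-5-methylhex-4-enoyl}-4-isopropyl-1,3-oxazolidin-2-one
Conditions: NaN(SiMe3)2 (1.05 equiv), THF, −78 °C; then 7, −78 → −40 °C
Reagents that add atoms: none
Why: Evans asymmetric alkylation: the chelated (Z)-sodium enolate is alkylated on the face opposite the isopropyl group, which sets the benzylic centre (the future C10) as R in the imide. One equivalent of base and a cold quench protect the acidic α-aryl proton.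

Step 5
Reactants: 8 alkylated imide
Product: 9 (2R)-2-[2,3-dimethoxy-5-(methoxymethoxy)phenyl]-5-methylhex-4-en-1-ol
Conditions: LiBH4, MeOH (1 equiv), THF, 0 °C
Reagents that add atoms: none
Why: Reductive removal of the auxiliary by hydride attack on the exocyclic carbonyl gives the primary alcohol; after this step the stereocentre is no longer α to a carbonyl and is configurationally secure.

Step 6
Reactants: 9 primary alcohol
Product: 10 tert-butyl({(2R)-2-[2,3-dimethoxy-5-(methoxymethoxy)phenyl]-5-methylhex-4-en-1-yl}oxy)dimethylsilane
Conditions: t-BuMe2SiCl, imidazole, DMF, rt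
Reagents that add atoms: tert-butyldimethylsilyl chloride, CC(C)(C)[Si](C)(C)Cl
Why: Standard silylation; the bulky, poorly coordinating silyl ether keeps the side-chain oxygen from acting as a second directing group in the metalations.

Step 7
Reactants: 10 silyl ether; 7 prenyl bromide
Product: 12 tert-butyl({(2R)-2-[2,3-dimethoxy-5-(methoxymethoxy)-4-(3-methylbut-2-en-1-yl)phenyl]-5-methylhex-4-en-1-yl}oxy)dimethylsilane, via aryllithium 11 (not isolated)
Conditions: n-BuLi, TMEDA, THF, −78 → 0 °C; CuBr·SMe2, −78 °C; then 7, −78 °C → rt
Reagents that add atoms: none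
Why: Directed ortho-metalation: the C–H between the methoxymethoxy and methoxy groups is acidified and coordinated by both oxygens, so lithiation is site-selective. Transmetalation to copper gives SN2 rather than SN2′ coupling with the allylic bromide, placing prenyl on the future C6.

Step 8
Reactants: 12 prenylated arene; 13 geranyl bromide ((2E)-1-bromo-3,7-dimethylocta-2,6-diene)
Product: 15 tert-butyl{[(2R)-2-Ar-5-methylhex-4-en-1-yl]oxy}dimethylsilane, via aryllithium 14 (not isolated)
Conditions: s-BuLi, TMEDA, THF, −78 °C; CuBr·SMe2, −78 °C; then 13, −78 °C → rt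
Reagents that add atoms: none
Why: Second directed ortho-metalation at the last position ortho to the methoxymethoxy group (the future C2), favoured kinetically at −78 °C over lateral deprotonation of the benzylic–allylic methylene. Copper-mediated SN2 allylation keeps the E geometry of the geranyl unit.

Step 9
Reactants: 15 hexasubstituted silyl ether
Product: 16 (2R)-2-Ar-5-methylhex-4-en-1-ol
Conditions: Bu4NF, THF, 0 °C → rt
Reagents that add atoms: none
Why: Fluoride cleavage of the primary silyl ether; the aryl methoxymethyl ether and the olefins are inert.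

Step 10
Reactants: 16 primary alcohol
Product: 17 (2R)-2-Ar-5-methylhex-4-enal
Conditions: Dess–Martin periodinane, CH2Cl2, 0 °C → rt
Reagents that add atoms: none
Why: Dess–Martin oxidation under near-neutral conditions; the twisted, di-ortho-substituted aryl ring disfavours enolisation of the α-aryl aldehyde, which is used at once.

Step 11
Reactants: 17 aldehyde
Product: 18 (3S)-3-Ar-1,1-dibromo-6-methylhepta-1,5-diene
Conditions: CBr4, PPh3, Et3N, CH2Cl2, 0 °C
Reagents that add atoms: carbon tetrabromide, BrC(Br)(Br)Br
Why: First stage of the Corey–Fuchs sequence (dibromo-olefination), adding the future C8 with a non-basic ylide, so the α-stereocentre is not at risk; the descriptor changes to S only through the priority order.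

Step 12
Reactants: 18 dibromo-olefin
Product: 20 methyl (4S)-4-Ar-7-methyloct-6-en-2-ynoate, via lithium acetylide 19 (not isolated)
Conditions: n-BuLi (2.1 equiv), THF, −78 °C; then cannulated into ClCO2Me, THF, −78 °C
Reagents that add atoms: methyl chloroformate, COC(=O)Cl
Why: Second stage of the Corey–Fuchs sequence: bromine–lithium exchange, 1,2-shift and deprotonation give the acetylide, which is acylated by the chloroformate to the ynoate carrying the future C7. Inverse addition at −78 °C keeps the product away from excess base.

Step 13
Reactants: 20 ynoate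
Product: 21 methyl (2Z,4S)-4-Ar-3,7-dimethylocta-2,6-dienoate
Conditions: Me2CuLi (from CuI, MeLi), THF, −78 °C; MeOH quench at −78 °C
Reagents that add atoms: lithium dimethylcuprate, [Li+].C[Cu-]C
Why: Syn-carbocupration of the ynoate puts methyl and copper on the same side, so after cold protonation C10 and the ester are cis: the (Z)-trisubstituted enoate that ring B requires. Quenching before warming avoids E/Z scrambling through the allenoate.

Step 14
Reactants: 21 (Z)-enoate
Product: 22 (2Z,4S)-4-Ar-3,7-dimethylocta-2,6-dien-1-ol
Conditions: i-Bu2AlH (2.5 equiv), CH2Cl2, −78 °C; aq. KNaC4H4O6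
Reagents that add atoms: none
Why: 1,2-Reduction of the enoate by two hydride equivalents gives the allylic alcohol with the olefin geometry unchanged.

Step 15
Reactants: 22 (Z)-allylic alcohol
Product: 23 (2Z,4S)-4-Ar-3,7-dimethylocta-2,6-dien-1-yl methyl carbonate
Conditions: ClCO2Me, pyridine, CH2Cl2, 0 °C
Reagents that add atoms: methyl chloroformate, COC(=O)Cl
Why: Acylation of the primary allylic alcohol to the methyl carbonate, a leaving group that releases its own base (methoxide) on ionisation.

Step 16
Reactants: 23 methoxymethyl-protected carbonate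
Product: 25 (2Z,4S)-4-{2-[(2E)-3,7-dimethylocta-2,6-dien-1-yl]-3-hydroxy-5,6-dimethoxy-4-(3-methylbut-2-en-1-yl)phenyl}-3,7-dimethylocta-2,6-dien-1-yl methyl carbonate, via aryl trimethylsilyl ether 24 (not isolated)
Conditions: Me3SiOSO2CF3, 2,2′-bipyridyl, CH2Cl2, 0 °C; then H2O, rt
Reagents that add atoms: none
Why: Silyl triflate/bipyridyl cleavage of an aromatic methoxymethyl ether runs through the aryl silyl ether under buffered, aprotic conditions, so neither the allylic carbonate nor the ortho-prenyl and ortho-geranyl phenol (prone to acid-induced chroman formation) meets free acid.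

Step 17
Reactants: 25 hexasubstituted phenol with (Z)-allylic methyl carbonate
Product: 26 (5S,8aR)-8a-[(2E)-3,7-dimethylocta-2,6-dien-1-yl]-3,4-dimethoxy-6-methyl-2,5-bis(3-methylbut-2-en-1-yl)-5,8-dihydronaphthalen-1(8aH)-one
Conditions: Pd2(dba)3·CHCl3 (2.5 mol %), DACH-phenyl Trost ligand (7.5 mol %, the enantiomer that favours the 8aR isomer), CH2Cl2 (0.01 M), 0 °C
Reagents that add atoms: none
Why: Zerovalent palladium ionises the allylic carbonate with loss of CO2 to an anti-configured cationic η3-allyl complex (C7–C8–C9) and methoxide, which deprotonates the phenol; the phenoxide then attacks the primary terminus C7 through its ortho carbon C2 on the allyl face remote from the metal, an intramolecular Tsuji–Trost alkylation whose closest known relatives are the palladium-catalysed allylic dearomatisations of phenols and naphthols. Ring B closes in a six-membered mode (6-exo with respect to the allyl unit), whereas attack through oxygen would need an eight-membered ring and attack at C9 a four-membered one, and the other ortho carbon C6 cannot reach the allyl unit. Because C2 already carries geranyl, the cyclohexa-2,4-dienone cannot return to a phenol, and its fully substituted diene resists Diels–Alder dimerisation. The (Z)-olefin is needed because it places C10 anti on the allyl unit; syn/anti exchange would have to pass through a tertiary σ-palladium species at C9 and is slow. The only new stereocentre, C2, is set by which face of the arene meets C7: in one transition state C11 lies close to the C4 methoxy oxygen (allylic 1,3-strain; leads to the required 8aR isomer, geranyl trans to C11), in the other it lies syn to the rising geranyl methylene (a syn-pentane contact; leads to the epimer), so the substrate bias should be small and the chiral pocket of the Trost ligand is relied on to select the first. The reaction is run cold and stopped at full conversion so that re-ionisation of the doubly activated C2–C7 bond cannot equilibrate the product.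

Step 18
Reactants: 26 bicyclic dienone
Product: 28 (5R,8aR)-8a-[(2E)-3,7-dimethylocta-2,6-dien-1-yl]-3-hydroxy-6-methyl-2,5-bis(3-methylbut-2-en-1-yl)-4a,5,8,8a-tetrahydronaphthalene-1,4-dione (C4a epimers), via methoxy enedione 27 (not isolated)
Conditions: aq. HCl (1 M), THF, 0 °C → rt; then aq. LiOH (degassed), 40 °C; then aq. HCl to pH 3
Reagents that add atoms: water, O; lithium hydroxide, [Li+].[OH-]
Why: Acid-catalysed hydrolysis of the cross-conjugated enol ether (C-protonation at C3) unmasks the C4 ketone; the remaining methoxy group is then part of a 2-methoxy-ene-1,4-dione and is displaced by hydroxide through addition–elimination at C5 (vinylogous ester saponification). The C3 configuration is irrelevant because the centre is enolised in the next step, and the C10 descriptor changes to R only through the priority order.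

Step 19
Reactants: 28 hydroxy enedione (diosphenol)
Product: 29 (4aR,5S,8aR)-8a-[(2E)-3,7-dimethylocta-2,6-dien-1-yl]-3,4a-dihydroxy-6-methyl-2,5-bis(3-methylbut-2-en-1-yl)-4a,5,8,8a-tetrahydronaphthalene-1,4-dione
Conditions: LiN(i-Pr)2 (2.4 equiv), THF, −78 → −40 °C; 2-(phenylsulfonyl)-3-phenyloxaziridine, −78 °C; AcOH
Reagents that add atoms: 2-(phenylsulfonyl)-3-phenyloxaziridine, O=S(=O)(N1OC1c1ccccc1)c1ccccc1
Why: Enolate hydroxylation with the Davis oxaziridine on a dianion: the first equivalent of base ionises the vinylogous acid (which also shuts off deprotonation of the C6 prenyl methylene), the second removes the C3 proton next to the C4 ketone, and the more basic C3 enolate carbon is the one oxidised. Oxygen should arrive on the convex face of C3, opposite the C7–C8=C9 arc of ring B and the C10 prenyl group, that is cis to geranyl and to the C10 hydrogen; the anionic diketonate also disfavours retro-aldol cleavage of the new alkoxide.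

Step 20
Reactants: 29 α-ketol
Product: 30 CNP0323114.1, the tetracycle with rings A to D as labelled in the analysis (2R,3R,4R,10S,12S)
Conditions: Me2AlCl (3.5 equiv), CH2Cl2, −78 → −20 °C; aq. KNaC4H4O6
Reagents that add atoms: none
Why: Lewis-acid Prins cyclisation with oxygen termination: the aluminium-chelated C4 ketone is attacked by C12 of the C10 prenyl group (ring C), and the tertiary C13 cation is captured by the C5 enol oxygen (ring D). The tether can reach only the face of C4 on which C10 lies, which makes ring C cis-fused and the diol cis, and only the orientation with C13 over C5 can close ring D, which fixes C12; the methyl groups on aluminium take up the protons released.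

## Compound list

1 | (2,3-dimethoxyphenyl)acetic acid | COc1cccc(CC(=O)O)c1OC | starting material
2 | (4R)-4-isopropyl-1,3-oxazolidin-2-one | CC(C)[C@@H]1COC(=O)N1 | starting material
3 | (4R)-3-[(2,3-dimethoxyphenyl)acetyl]-4-isopropyl-1,3-oxazolidin-2-one | COc1cccc(CC(=O)N2[C@H](C(C)C)COC2=O)c1OC | intermediate
4 | (4R)-3-{[2,3-dimethoxy-5-(4,4,5,5-tetramethyl-1,3,2-dioxaborolan-2-yl)phenyl]acetyl}-4-isopropyl-1,3-oxazolidin-2-one (formed and consumed in step 2) | COc1cc(B2OC(C)(C)C(C)(C)O2)cc(CC(=O)N3[C@H](C(C)C)COC3=O)c1OC | intermediate
5 | (4R)-3-[(5-hydroxy-2,3-dimethoxyphenyl)acetyl]-4-isopropyl-1,3-oxazolidin-2-one | COc1cc(O)cc(CC(=O)N2[C@H](C(C)C)COC2=O)c1OC | intermediate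
6 | (4R)-3-{[2,3-dimethoxy-5-(methoxymethoxy)phenyl]acetyl}-4-isopropyl-1,3-oxazolidin-2-one | COCOc1cc(CC(=O)N2[C@H](C(C)C)COC2=O)c(OC)c(OC)c1 | intermediate
7 | prenyl bromide (1-bromo-3-methylbut-2-ene) | CC(C)=CCBr | starting material
8 | (4R)-3-{(2R)-2-[2,3-dimethoxy-5-(methoxymethoxy)phenyl]-5-methylhex-4-enoyl}-4-isopropyl-1,3-oxazolidin-2-one | COCOc1cc([C@@H](CC=C(C)C)C(=O)N2[C@H](C(C)C)COC2=O)c(OC)c(OC)c1 | intermediate
9 | (2R)-2-[2,3-dimethoxy-5-(methoxymethoxy)phenyl]-5-methylhex-4-en-1-ol | COCOc1cc([C@@H](CC=C(C)C)CO)c(OC)c(OC)c1 | intermediate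
10 | tert-butyl({(2R)-2-[2,3-dimethoxy-5-(methoxymethoxy)phenyl]-5-methylhex-4-en-1-yl}oxy)dimethylsilane | COCOc1cc([C@@H](CC=C(C)C)CO[Si](C)(C)C(C)(C)C)c(OC)c(OC)c1 | intermediate
11 | aryllithium from 10, lithium on the ring carbon between the methoxymethoxy and methoxy groups (formed and consumed in step 7) | COCOc1cc([C@@H](CC=C(C)C)CO[Si](C)(C)C(C)(C)C)c(OC)c(OC)c1[Li] | intermediate
12 | tert-butyl({(2R)-2-[2,3-dimethoxy-5-(methoxymethoxy)-4-(3-methylbut-2-en-1-yl)phenyl]-5-methylhex-4-en-1-yl}oxy)dimethylsilane | COCOc1cc([C@@H](CC=C(C)C)CO[Si](C)(C)C(C)(C)C)c(OC)c(OC)c1CC=C(C)C | intermediate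
13 | geranyl bromide ((2E)-1-bromo-3,7-dimethylocta-2,6-diene) | CC(C)=CCC/C(C)=C/CBr | starting material
14 | aryllithium from 12, lithium on the last free ring carbon, ortho to the methoxymethoxy group (formed and consumed in step 8) | COCOc1c([Li])c([C@@H](CC=C(C)C)CO[Si](C)(C)C(C)(C)C)c(OC)c(OC)c1CC=C(C)C | intermediate
15 | tert-butyl{[(2R)-2-Ar-5-methylhex-4-en-1-yl]oxy}dimethylsilane | COCOc1c(C/C=C(\C)CCC=C(C)C)c([C@@H](CC=C(C)C)CO[Si](C)(C)C(C)(C)C)c(OC)c(OC)c1CC=C(C)C | intermediate
16 | (2R)-2-Ar-5-methylhex-4-en-1-ol | COCOc1c(C/C=C(\C)CCC=C(C)C)c([C@@H](CC=C(C)C)CO)c(OC)c(OC)c1CC=C(C)C | intermediate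
17 | (2R)-2-Ar-5-methylhex-4-enal | COCOc1c(C/C=C(\C)CCC=C(C)C)c([C@@H](CC=C(C)C)C=O)c(OC)c(OC)c1CC=C(C)C | intermediate
18 | (3S)-3-Ar-1,1-dibromo-6-methylhepta-1,5-diene | COCOc1c(C/C=C(\C)CCC=C(C)C)c([C@@H](CC=C(C)C)C=C(Br)Br)c(OC)c(OC)c1CC=C(C)C | intermediate
19 | [(3S)-3-Ar-6-methylhept-5-en-1-yn-1-yl]lithium (formed and consumed in step 12) | COCOc1c(C/C=C(\C)CCC=C(C)C)c([C@@H](CC=C(C)C)C#C[Li])c(OC)c(OC)c1CC=C(C)C | intermediate
20 | methyl (4S)-4-Ar-7-methyloct-6-en-2-ynoate | COCOc1c(C/C=C(\C)CCC=C(C)C)c([C@@H](CC=C(C)C)C#CC(=O)OC)c(OC)c(OC)c1CC=C(C)C | intermediate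
21 | methyl (2Z,4S)-4-Ar-3,7-dimethylocta-2,6-dienoate | COCOc1c(C/C=C(\C)CCC=C(C)C)c([C@@H](CC=C(C)C)/C(C)=C\C(=O)OC)c(OC)c(OC)c1CC=C(C)C | intermediate
22 | (2Z,4S)-4-Ar-3,7-dimethylocta-2,6-dien-1-ol | COCOc1c(C/C=C(\C)CCC=C(C)C)c([C@@H](CC=C(C)C)/C(C)=C\CO)c(OC)c(OC)c1CC=C(C)C | intermediate
23 | (2Z,4S)-4-Ar-3,7-dimethylocta-2,6-dien-1-yl methyl carbonate | COCOc1c(C/C=C(\C)CCC=C(C)C)c([C@@H](CC=C(C)C)/C(C)=C\COC(=O)OC)c(OC)c(OC)c1CC=C(C)C | intermediate
24 | trimethylsilyl ether of phenol 25 (trimethylsilyloxy in place of the methoxymethoxy group of 23; formed and consumed in step 16) | C[Si](C)(C)Oc1c(C/C=C(\C)CCC=C(C)C)c([C@@H](CC=C(C)C)/C(C)=C\COC(=O)OC)c(OC)c(OC)c1CC=C(C)C | intermediate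
25 | (2Z,4S)-4-{2-[(2E)-3,7-dimethylocta-2,6-dien-1-yl]-3-hydroxy-5,6-dimethoxy-4-(3-methylbut-2-en-1-yl)phenyl}-3,7-dimethylocta-2,6-dien-1-yl methyl carbonate | CC(C)=CCC/C(C)=C/Cc1c(O)c(CC=C(C)C)c(OC)c(OC)c1[C@@H](CC=C(C)C)/C(C)=C\COC(=O)OC | intermediate
26 | (5S,8aR)-8a-[(2E)-3,7-dimethylocta-2,6-dien-1-yl]-3,4-dimethoxy-6-methyl-2,5-bis(3-methylbut-2-en-1-yl)-5,8-dihydronaphthalen-1(8aH)-one | CC(C)=CCC/C(C)=C/C[C@]12CC=C(C)[C@H](CC=C(C)C)C2=C(OC)C(OC)=C(CC=C(C)C)C1=O | intermediate
27 | (5R,8aR)-8a-[(2E)-3,7-dimethylocta-2,6-dien-1-yl]-3-methoxy-6-methyl-2,5-bis(3-methylbut-2-en-1-yl)-4a,5,8,8a-tetrahydronaphthalene-1,4-dione, C4a epimers (formed and consumed in step 18) | CC(C)=CCC/C(C)=C/C[C@]12CC=C(C)[C@H](CC=C(C)C)C2C(=O)C(OC)=C(CC=C(C)C)C1=O | intermediate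
28 | (5R,8aR)-8a-[(2E)-3,7-dimethylocta-2,6-dien-1-yl]-3-hydroxy-6-methyl-2,5-bis(3-methylbut-2-en-1-yl)-4a,5,8,8a-tetrahydronaphthalene-1,4-dione, C4a epimers | CC(C)=CCC/C(C)=C/C[C@]12CC=C(C)[C@H](CC=C(C)C)C2C(=O)C(O)=C(CC=C(C)C)C1=O | intermediate
29 | (4aR,5S,8aR)-8a-[(2E)-3,7-dimethylocta-2,6-dien-1-yl]-3,4a-dihydroxy-6-methyl-2,5-bis(3-methylbut-2-en-1-yl)-4a,5,8,8a-tetrahydronaphthalene-1,4-dione | CC(C)=CCC/C(C)=C/C[C@]12CC=C(C)[C@H](CC=C(C)C)[C@]2(O)C(=O)C(O)=C(CC=C(C)C)C1=O | intermediate
30 | CNP0323114.1: tetracycle of rings A to D as labelled in the analysis, geranyl on C2, prenyl on C6, hydroxyls on C3 and C4, (2R,3R,4R,10S,12S) | CC(C)=CCC/C(C)=C/C[C@]12CC=C(C)[C@@H]3C[C@@H]4C(C)(C)OC(=C(CC=C(C)C)C1=O)[C@]4(O)[C@@]32O | target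

## Step count and steps least certain to work

Total step count: 20. Longest linear sequence: 20 steps, from 1 to 30; compounds 2, 7 and 13 enter this sequence as commercial reagents.

**Step 17 (key step).**
- What may go wrong: insufficient or inverted facial selection at C2, because the preset C10 centre and the ligand may pull in opposite directions; loss of a β-hydrogen from the allyl complex to give a 1,3-diene when cyclisation is slow; re-ionisation of the C2–C7 bond with equilibration of the epimers.
- Fallback: an alkylative dearomatisation without a transition metal, setting out from 22 and returning at 26. The methoxymethyl group of 22 is removed with HCl in methanol at 0 °C to give the phenol diol (2Z,4S)-4-{2-[(2E)-3,7-dimethylocta-2,6-dien-1-yl]-3-hydroxy-5,6-dimethoxy-4-(3-methylbut-2-en-1-yl)phenyl}-3,7-dimethylocta-2,6-dien-1-ol F1. The primary allylic alcohol is converted by an Appel reaction (CBr4, PPh3) into the allylic bromide 3-[(2Z,4S)-1-bromo-3,7-dimethylocta-2,6-dien-4-yl]-2-[(2E)-3,7-dimethylocta-2,6-dien-1-yl]-4,5-dimethoxy-6-(3-methylbut-2-en-1-yl)phenol F2. Its lithium phenoxide (LiN(SiMe3)2, toluene, −78 → 0 °C) is expected to close ring B by intramolecular ortho-C-alkylation to 26. Facial selection then rests on the substrate alone, and the epimers would be separated at 26.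

**Step 20.**
- What may go wrong: a concerted ene pathway in which C13 lies over the C4 oxygen, which gives an isopropenyl carbinol that cannot close ring D; participation of the geranyl olefin at C4 (bridged closure); an α-ketol shift at C3/C4 under the Lewis acid.
- Fallback: a staged closure setting out from 29 and returning at 30. TiCl4 with 2,6-di-tert-butylpyridine at −78 °C is expected to give the halo-Prins product, the ring-C-closed chlorohydrin F3 (C13 as a tertiary chloride, C5 enol free, C12 epimers). Silver triflate (AgOSO2CF3) with the same base then ionises the tertiary chloride so that the C5 enol oxygen closes ring D to 30. The C12 epimer that cannot close can fragment back to 29 and be recycled.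

**Step 19.**
- What may go wrong: incomplete second deprotonation; oxidation at C6 of the diketonate or electron transfer from the electron-rich dianion; delivery of oxygen from the concave face.
- Fallback: hydroxylation before the enol is unmasked, setting out from 26 and returning at 29. Hydrolysis of 26 with dilute acid alone is stopped at the methoxy enedione 27, which is isolated. Its monoanion (KN(SiMe3)2, THF, −78 °C) is oxidised with the same oxaziridine to the methoxy ketol (4aR,5S,8aR)-8a-[(2E)-3,7-dimethylocta-2,6-dien-1-yl]-4a-hydroxy-3-methoxy-6-methyl-2,5-bis(3-methylbut-2-en-1-yl)-4a,5,8,8a-tetrahydronaphthalene-1,4-dione F4. Nucleophilic demethylation of the vinylogous ester (LiCl, DMSO, 100 °C) then gives 29.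

**Step 8.**
- What may go wrong: lateral deprotonation of the benzylic–allylic prenyl methylene in place of ring metalation; slow lithiation at the crowded position; sluggish coupling of the hindered arylcopper species.
- Fallback: the geranyl position is marked with bromine before any olefin is present, setting out from 6 and returning at 15.
  - Bromination of 6 (N-bromosuccinimide, MeCN, 0 °C) para to the methoxy group gives (4R)-3-{[2-bromo-5,6-dimethoxy-3-(methoxymethoxy)phenyl]acetyl}-4-isopropyl-1,3-oxazolidin-2-one F5.
  - Alkylation with 7 as in step 4 gives (4R)-3-{(2R)-2-[2-bromo-5,6-dimethoxy-3-(methoxymethoxy)phenyl]-5-methylhex-4-enoyl}-4-isopropyl-1,3-oxazolidin-2-one F6.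
  - LiBH4 reduction gives (2R)-2-[2-bromo-5,6-dimethoxy-3-(methoxymethoxy)phenyl]-5-methylhex-4-en-1-ol F7, and silylation gives its tert-butyldimethylsilyl ether F8.
  - Bromine–lithium exchange (n-BuLi, −78 °C), transmetalation with CuBr·SMe2 and coupling with 13 give tert-butyl({(2R)-2-[2-[(2E)-3,7-dimethylocta-2,6-dien-1-yl]-5,6-dimethoxy-3-(methoxymethoxy)phenyl]-5-methylhex-4-en-1-yl}oxy)dimethylsilane F9.
  - Directed metalation of F9 at the carbon between the two oxygen substituents and coupling with 7, as in step 7, then give 15.

**Step 12 (with step 13).**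
- What may go wrong: erosion of the C10 configuration by deprotonation γ to the ynoate (allenoate formation) during acylation or cuprate addition.
- Fallback: a route that never passes through an ynoate, setting out from 18 and returning at 22. The acetylide from 18 (n-BuLi, −78 °C) is trapped with paraformaldehyde to give the propargylic alcohol (4S)-4-Ar-7-methyloct-6-en-2-yn-1-ol F10. Alkoxide-directed syn-carbomagnesiation with MeMgBr and catalytic Fe(acac)3 (trivalent iron) places the methyl group on the distal alkyne carbon and, after protonation, gives the (Z)-allylic alcohol 22 directly.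

## Further compounds

F1 | step 17 | (2Z,4S)-4-{2-[(2E)-3,7-dimethylocta-2,6-dien-1-yl]-3-hydroxy-5,6-dimethoxy-4-(3-methylbut-2-en-1-yl)phenyl}-3,7-dimethylocta-2,6-dien-1-ol | Oc1c(C/C=C(\C)CCC=C(C)C)c([C@@H](CC=C(C)C)/C(C)=C\CO)c(OC)c(OC)c1CC=C(C)C
F2 | step 17 | 3-[(2Z,4S)-1-bromo-3,7-dimethylocta-2,6-dien-4-yl]-2-[(2E)-3,7-dimethylocta-2,6-dien-1-yl]-4,5-dimethoxy-6-(3-methylbut-2-en-1-yl)phenol | Oc1c(C/C=C(\C)CCC=C(C)C)c([C@@H](CC=C(C)C)/C(C)=C\CBr)c(OC)c(OC)c1CC=C(C)C
F3 | step 20 | ring-C-closed chlorohydrin: rings A, B and C of 30 with C13 as a 2-chloropropan-2-yl group on C12 and a free enol hydroxyl on C5 (C12 epimers) | CC(C)=CCC/C(C)=C/C[C@]12CC=C(C)[C@@H]3CC(C(C)(C)Cl)[C@](O)(C(O)=C(CC=C(C)C)C1=O)[C@@]32O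
F4 | step 19 | (4aR,5S,8aR)-8a-[(2E)-3,7-dimethylocta-2,6-dien-1-yl]-4a-hydroxy-3-methoxy-6-methyl-2,5-bis(3-methylbut-2-en-1-yl)-4a,5,8,8a-tetrahydronaphthalene-1,4-dione | CC(C)=CCC/C(C)=C/C[C@]12CC=C(C)[C@H](CC=C(C)C)[C@]2(O)C(=O)C(OC)=C(CC=C(C)C)C1=O
F5 | step 8 | (4R)-3-{[2-bromo-5,6-dimethoxy-3-(methoxymethoxy)phenyl]acetyl}-4-isopropyl-1,3-oxazolidin-2-one | COCOc1c(Br)c(CC(=O)N2[C@H](C(C)C)COC2=O)c(OC)c(OC)c1
F6 | step 8 | (4R)-3-{(2R)-2-[2-bromo-5,6-dimethoxy-3-(methoxymethoxy)phenyl]-5-methylhex-4-enoyl}-4-isopropyl-1,3-oxazolidin-2-one | COCOc1c(Br)c([C@@H](CC=C(C)C)C(=O)N2[C@H](C(C)C)COC2=O)c(OC)c(OC)c1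
F7 | step 8 | (2R)-2-[2-bromo-5,6-dimethoxy-3-(methoxymethoxy)phenyl]-5-methylhex-4-en-1-ol | COCOc1c(Br)c([C@@H](CC=C(C)C)CO)c(OC)c(OC)c1
F8 | step 8 | tert-butyl({(2R)-2-[2-bromo-5,6-dimethoxy-3-(methoxymethoxy)phenyl]-5-methylhex-4-en-1-yl}oxy)dimethylsilane | COCOc1c(Br)c([C@@H](CC=C(C)C)CO[Si](C)(C)C(C)(C)C)c(OC)c(OC)c1
F9 | step 8 | tert-butyl({(2R)-2-[2-[(2E)-3,7-dimethylocta-2,6-dien-1-yl]-5,6-dimethoxy-3-(methoxymethoxy)phenyl]-5-methylhex-4-en-1-yl}oxy)dimethylsilane | COCOc1c(C/C=C(\C)CCC=C(C)C)c([C@@H](CC=C(C)C)CO[Si](C)(C)C(C)(C)C)c(OC)c(OC)c1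
F10 | step 12 | (4S)-4-Ar-7-methyloct-6-en-2-yn-1-ol | COCOc1c(C/C=C(\C)CCC=C(C)C)c([C@@H](CC=C(C)C)C#CCO)c(OC)c(OC)c1CC=C(C)C
A1 | alternative 1 | ring B ketone carrying the quaternary C2 (geranyl, 5-methylhex-4-enoyl) and, on C10, the side chain with the C13 triethylsilyl ether and the α-keto ester | CC(C)=CCC/C(C)=C/C[C@@]1(C(=O)CCC=C(C)C)CC=C(C)[C@H](C[C@H](C(C)(C)O[Si](CC)(CC)CC)C(=O)C(=O)OC)C1=O
A2 | alternative 1 | bicyclic cis-diol ester (rings B and C) | CC(C)=CCC/C(C)=C/C[C@@]1(C(=O)CCC=C(C)C)CC=C(C)[C@@H]2C[C@H](C(C)(C)O[Si](CC)(CC)CC)[C@](O)(C(=O)OC)[C@]12O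
A3 | alternative 2 | monocyclic triketone: ring A with C1, C3 and C4 carbonyls, C5 enol and C6 prenyl, C2 bearing geranyl and a 7-methyl-3-oxooct-6-enyl chain | CC(C)=CCC/C(C)=C/C[C@@]1(CCC(=O)CCC=C(C)C)C(=O)C(=O)C(O)=C(CC=C(C)C)C1=O
A4 | alternative 2 | tetracyclic C9 ketone (rings A to D, no C9 methyl) | CC(C)=CCC/C(C)=C/C[C@]12CCC(=O)[C@@H]3C[C@@H]4C(C)(C)OC(=C(CC=C(C)C)C1=O)[C@]4(O)[C@@]32O
A5 | alternative 3 | 2-[(2E)-3,7-dimethylocta-2,6-dien-1-yl]-2-(7-methyl-3-oxooct-6-en-1-yl)cyclohexane-1,3,5-trione | CC(C)=CCC/C(C)=C/CC1(CCC(=O)CCC=C(C)C)C(=O)CC(=O)CC1=O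
A6 | alternative 3 | cis-fused bicyclic ketol (rings A and B) | CC(C)=CCC/C(C)=C/C[C@]12CCC(=O)[C@H](CC=C(C)C)[C@]2(O)CC(=O)CC1=O
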